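The slowness of mono adduct's further reaction, set against the speed of its making, is what the next flask hangs on. The decision for that flask is how long to leave it and whether its charge of coupling partner is enough.

| setting | grey | ochre | teal | flask |
|---|---|---|---|---|
| substrate | 0.071 M | 0.071 M | 0.11 M | 0.071 M |
| coupling partner | 0.071 M | 0.28 M | 0.142 M | 0.142 M |
| remark | run made earlier | run made earlier | run made earlier |  |
| time |  |  |  | 40 h |

| run | time / h | mono adduct / % | substrate / % |
|---|---|---|---|
| grey | 0.500 | 34.9 | 63.9 |
| grey | 1.33 | 56.8 | 41.1 |
| grey | 3.00 | 70.4 | 25.3 |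
| grey | 6.00 | 77.2 | 16.6 |
| grey | 15.0 | 79.9 | 11.2 |
| grey | 30.0 | 80.6 | 10.9 |
| ochre | 0.500 | 77.0 | 15.7 |
| ochre | 1.33 | 77.8 | 1.0 |
| ochre | 3.00 | 57.9 | 0.6 |
| ochre | 6.00 | 32.1 | 1.2 |
| ochre | 15.0 | 7.8 | 0.5 |
| ochre | 30.0 | 1.5 | 0 |
| teal | 0.500 | 53.8 | 45.0 |
| teal | 1.50 | 77.8 | 17.5 |
| teal | 4.00 | 84.9 | 4.7 |
| teal | 12.0 | 85.0 | 0.9 |
| teal | 30.0 | 78.7 | 0 |

(standard deviation of a reading: 0.5 percentage points)

- a reading or a percentage of mono adduct counts all its forms, free or not

* the best time, 40 h at the latest, for mono adduct
* the amount of mono adduct, in percent of the substrate charged, at that time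

The ochre run gives both speeds as pseudo-first-order rates. The remainder that is neither substrate nor mono adduct is assumed here to have taken two coupling partner per substrate. Over the first 0.500 h of that run the substrate falls at 3.70 h⁻¹, with a mean c(coupling partner) of 0.247 M. Between 3.00 h and 15.0 h the mono adduct falls more slowly than that, at 0.167 h⁻¹, with a mean c(coupling partner) of 0.162 M. Each rate divided by its c(coupling partner), and the second divided by the first, gives s, the selectivity factor: the loss constant of mono adduct over that of substrate, read as 0.0689.

With both losses first order in coupling partner, c(coupling partner) cancels from the ratio of the substrate and mono adduct balances and time drops out. So long as coupling partner remains, this reckoning puts the peak of mono adduct in the flask where c(substrate)/c(mono adduct) equals s, with substrate at 5.65% and mono adduct at 82.0%. The grey run ended lower, at 80.6%, with 10.9% of substrate unreacted. The teal run, which differs from the flask in its substrate charge, read higher, 85.0% at 12.0 h, so the reckoned peak stands as an estimate for the flask. The balance for the flask still leaves 0.0663 M of coupling partner at the peak, so its charge stays as it is. Integrating the substrate loss, with coupling partner spent on substrate alone, puts the peak near 2.10 h, so the flask should be stopped about then rather than left to 40 h.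

The forecast puts 82% (range 80% to 84.5%) at 2.3 h (range 1.8 h to 3 h), later than the time reckoned here, and adds: “The maximum is flat.”

The flask gives 82.1% at 2.29 h.

    substrate + coupling partner → mono adduct (k = 0.260 M⁻¹ min⁻¹)
    coupling partner + mono adduct → double product (k = 0.00660 M⁻¹ min⁻¹)
    coupling partner + double product → triple product (k = 0.260 M⁻¹ min⁻¹)
    crystals ⇌ mono adduct, rate k4*(cs4 - [mono adduct]) while solid is left; crystals form when [mono adduct] > cs4 (solubility = 44.0 mM, k = 0.110 min⁻¹)
    coupling partner + mono adduct → over-reaction product (k = 0.0140 M⁻¹ min⁻¹)

In the flask at 2.29 h the ratio of substrate to mono adduct, crystals counted, stands at 0.0600, against s of 0.0689. The neighbouring flask, charged with 0.24 M of coupling partner (3.38 equiv), has the same s in this reckoning, which therefore gives 82.0% again. That flask reaches 81.8%. After 40.0 h it holds 1.16% of mono adduct, less than the 32.1% of the flask, and 31.6% of triple product.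

(The earlier runs and the new flask stem from a simulated flask from invented constants; noise was put on by code.)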